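**Plan**

1. Numbering used throughout: C1 quaternary carbon with methyl, C2 (isovalerate), C3, C4, C5 (tertiary alcohol), C6=C7 (enol ether), C8 and C17 (butenolide β- and α-carbons), C19 (lactone carbonyl), C9 (CH2), C10 (ring-fusion CH), C11=C12 (C11 carries methyl), C13, C14 (acetate); ring A is C1/C10–C14, the ten-membered ring is C1–C10.
2. Cuts, in retrosynthetic order: C6=C7 (ten-membered ring; vinylogous aldol, then loss of silanol), C2–C3 (alkylzinc addition to a C2 aldehyde), C10–C11 (ring A; 6-exo radical cyclization), C8–C9 (Heck reaction), C1–C14 (iridium-catalysed carbonyl tert-(hydroxy)prenylation).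
3. Enabling feature: with a C9=C10 double bond drawn in, C10 is the δ-terminus of the dienyl lactone C10=C9–C8=C17–C19=O, so a vinyl radical at C11 (tethered through C12–C13–C14–C1) closes ring A there and the butenolide re-forms with C9 as CH2. The C14 and C2 oxygens flank C1 as a 1,3-diol and are tied as an acetonide (temporary 1,3-dioxane, removed in step 9) to lock the chair.
4. Forward order: acyclic C12–C14/C1/C2/C10 unit (step 1), 1,3-dioxane, dienyl butenolide, ring A (step 8), C3–C6 chain on C2, ten-membered ring (step 20); the butenolide ring is bought as 3-methyltetronic acid.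
5. Stereochemistry: C14 and C1 are set together by the (R)-Tol-BINAP iridium catalyst made from [Ir(cod)Cl]2; C10 is relayed from them through the acetonide-locked chair in the key step; C2 comes from a catalyst-controlled alkylzinc addition; C5 comes from (S)-citramalic acid; the C6=C7 geometry is dictated by the ring.

Key step: step 8

Remark 1: the (R)-Tol-BINAP-modified iridium catalyst is assumed to give the (2S,3S) diol 3; the (S)-ligand is used if the sense is the reverse.
Remark 2: the catalyst formed from Ti(OiPr)4 and (1R,2R)-N,N'-bis(trifluoromethanesulfonyl)cyclohexane-1,2-diamine is assumed to direct the alkyl group to the aldehyde face that gives the (S) carbinol at C2, as it gives (S)-alcohols from simple aldehydes; otherwise its enantiomer is used.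

**Route**

Step 1
Reactants: 1 3-[(tert-butyldimethylsilyl)oxy]propan-1-ol; 2 2-ethenyl-2-methyloxirane (isoprene monoxide, racemic)
Product: 3 (2S,3S)-5-[(tert-butyldimethylsilyl)oxy]-2-ethenyl-2-methylpentane-1,3-diol
Conditions: π-allyliridium C,O-benzoate catalyst preformed from [Ir(cod)Cl]2, (R)-Tol-BINAP, 4-cyano-3-nitrobenzoic acid and allyl acetate (5 mol%), K3PO4 (5 mol%), THF, 60 °C
Reagents that add atoms: none
Why: In this redox-triggered carbonyl tert-(hydroxy)prenylation (transfer-hydrogenative allylation) the alcohol is dehydrogenated to the aldehyde, racemic 2 converges on one π-allyliridium alkoxide, and addition through the (E)-σ-allyl chair transition state should set C14 and the quaternary C1 together with the C14 hydroxyl anti to the C1 hydroxymethyl, the ligand fixing the absolute sense.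

Step 2
Reactants: 3 (2S,3S)-5-[(tert-butyldimethylsilyl)oxy]-2-ethenyl-2-methylpentane-1,3-diol
Product: 4 (4S,5S)-4-{2-[(tert-butyldimethylsilyl)oxy]ethyl}-5-ethenyl-2,2,5-trimethyl-1,3-dioxane
Conditions: 2,2-dimethoxypropane, PPTS (cat.), CH2Cl2, rt
Reagents that add atoms: 2,2-dimethoxypropane COC(C)(C)OC
Why: Acid-catalysed transacetalization closes the 1,3-diol to the acetonide, the temporary 1,3-dioxane that later controls step 8.

Step 3
Reactants: 5 4-hydroxy-3-methylfuran-2(5H)-one (3-methyltetronic acid)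
Product: 6 4-bromo-3-methylfuran-2(5H)-one
Conditions: (COBr)2, DMF (cat.), CH2Cl2, 0 °C to rt
Reagents that add atoms: oxalyl bromide O=C(Br)C(=O)Br
Why: Vilsmeier-type deoxybromination of the vinylogous acid should give the β-bromobutenolide.

Step 4
Reactants: 4 (4S,5S)-4-{2-[(tert-butyldimethylsilyl)oxy]ethyl}-5-ethenyl-2,2,5-trimethyl-1,3-dioxane; 6 4-bromo-3-methylfuran-2(5H)-one
Product: 7 4-[(E)-2-[(4S,5S)-4-{2-[(tert-butyldimethylsilyl)oxy]ethyl}-2,2,5-trimethyl-1,3-dioxan-5-yl]ethenyl]-3-methylfuran-2(5H)-one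
Conditions: Pd(OAc)2 (10 mol%), Bu4NCl, NaHCO3, DMF, 70 °C
Reagents that add atoms: none
Why: In this Heck reaction under Jeffery conditions the vinyl-palladium species from 6 should insert the vinyl group at its unhindered terminal carbon C9, and β-hydride elimination can only take place from C9 because C1 is quaternary, so the (E)-diene and the C8–C9 bond should form cleanly.

Step 5
Reactants: 7 4-[(E)-2-[(4S,5S)-4-{2-[(tert-butyldimethylsilyl)oxy]ethyl}-2,2,5-trimethyl-1,3-dioxan-5-yl]ethenyl]-3-methylfuran-2(5H)-one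
Product: 8 4-[(E)-2-[(4S,5S)-4-(2-hydroxyethyl)-2,2,5-trimethyl-1,3-dioxan-5-yl]ethenyl]-3-methylfuran-2(5H)-one
Conditions: HF·pyridine, pyridine, THF, 0 °C to rt
Reagents that add atoms: none
Why: Buffered fluoride cleaves the primary silyl ether and should leave the acetonide and the base-sensitive butenolide intact.

Step 6
Reactants: 8 4-[(E)-2-[(4S,5S)-4-(2-hydroxyethyl)-2,2,5-trimethyl-1,3-dioxan-5-yl]ethenyl]-3-methylfuran-2(5H)-one
Product: 9 2-[(4S,5S)-2,2,5-trimethyl-5-[(E)-2-(4-methyl-5-oxo-2,5-dihydrofuran-3-yl)ethenyl]-1,3-dioxan-4-yl]acetaldehyde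
Conditions: TEMPO (10 mol%), PhI(OAc)2, CH2Cl2, rt
Reagents that add atoms: none
Why: The nitroxyl-catalysed oxidation stops at the aldehyde under near-neutral conditions that should spare the acetonide and the diene.

Step 7
Reactants: 9 2-[(4S,5S)-2,2,5-trimethyl-5-[(E)-2-(4-methyl-5-oxo-2,5-dihydrofuran-3-yl)ethenyl]-1,3-dioxan-4-yl]acetaldehyde
Product: 10 4-[(E)-2-[(4S,5S)-4-[(2Z)-3-iodobut-2-en-1-yl]-2,2,5-trimethyl-1,3-dioxan-5-yl]ethenyl]-3-methylfuran-2(5H)-one
Conditions: EtPPh3I, n-BuLi, THF, 0 °C; I2, −78 °C; NaN(SiMe3)2, −78 to −20 °C; then 9, −78 °C to rt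
Reagents that add atoms: ethyltriphenylphosphonium iodide CC[P+](c1ccccc1)(c1ccccc1)c1ccccc1.[I-]; iodine II
Why: Stork–Zhao-type Wittig olefination with the α-iodo ylide should give the 2-iodo-2-alkene with the Z isomer favoured, and the geometry is not critical because the derived vinyl radical inverts rapidly.

Step 8
Reactants: 10 4-[(E)-2-[(4S,5S)-4-[(2Z)-3-iodobut-2-en-1-yl]-2,2,5-trimethyl-1,3-dioxan-5-yl]ethenyl]-3-methylfuran-2(5H)-one
Product: 12 3-methyl-4-{[(4aS,5S,8aS)-2,2,4a,6-tetramethyl-4a,5,8,8a-tetrahydro-4H-1,3-benzodioxin-5-yl]methyl}furan-2(5H)-one, via deconjugated alkylidene lactone 11 (not isolated)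
Conditions: Bu3SnH (1.3 equiv, syringe pump), AIBN (0.2 equiv), PhH (0.01 M), 80 °C; then DBU (0.3 equiv), CH2Cl2, rt
Reagents that add atoms: none
Why: Bu3Sn• abstracts iodine from 10 and the σ-vinyl radical at C11 adds to C10, the terminus of the dienyl lactone, to give a radical delocalised over C9, C17 and the lactone carbonyl that is quenched by Bu3SnH at C17 or C9; DBU then brings the C8=C9 isomer 11 into conjugation (C8=C17), so that C9 ends as the CH2 of the target. The closest known reaction type is the Bu3SnH-mediated vinyl (aryl-type) radical cyclization onto an electron-poor alkene, here in its vinylogous (1,6-Giese) form. Ring A (C1, C10–C14) closes in the 6-exo-trig mode with the C11=C12 double bond kept inside the ring. The new stereocenter C10 is controlled by the acetonide: its chair holds the C13 arm equatorial on C14 (an axial arm would meet the axial acetonide methyl) and therefore the dienyl arm axial on C1, so ring A can only form as the chair with the C14 oxygen axial and C2 equatorial, and the reacting diene terminus takes the equatorial site, which puts C9 cis to the C1 methyl and trans to C2 (the axial alternative clashes with the C14 oxygen). The step needs attack at C10 and not C9 (secured by the stabilised radical that only C10 attack gives and by 6-exo over 7-endo closure), cyclization faster than direct reduction or hydrogen shift (secured by slow addition of Bu3SnH at high dilution and by the gauche, pre-organised arms on the dioxane), and no dependence on the iodide geometry (the vinyl radical inverts rapidly).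

Step 9
Reactants: 12 3-methyl-4-{[(4aS,5S,8aS)-2,2,4a,6-tetramethyl-4a,5,8,8a-tetrahydro-4H-1,3-benzodioxin-5-yl]methyl}furan-2(5H)-one
Product: 13 4-{[(1S,5S,6S)-5-hydroxy-6-(hydroxymethyl)-2,6-dimethylcyclohex-2-en-1-yl]methyl}-3-methylfuran-2(5H)-one
Conditions: AcOH/THF/H2O (3:1:1), 45 °C
Reagents that add atoms: none
Why: Mild acid hydrolysis removes the temporary acetonide once it has served and should leave the lactone and the trisubstituted alkene untouched.

Step 10
Reactants: 13 4-{[(1S,5S,6S)-5-hydroxy-6-(hydroxymethyl)-2,6-dimethylcyclohex-2-en-1-yl]methyl}-3-methylfuran-2(5H)-one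
Product: 14 (1R,2S,6S)-6-hydroxy-1,3-dimethyl-2-[(4-methyl-5-oxo-2,5-dihydrofuran-3-yl)methyl]cyclohex-3-ene-1-carbaldehyde
Conditions: TEMPO (20 mol%), PhI(OAc)2 (1.1 equiv), CH2Cl2, rt
Reagents that add atoms: none
Why: The nitroxyl-catalysed oxidation is selective for the primary alcohol over the secondary C14 alcohol, and the quaternary α-carbon rules out epimerisation or elimination of the β-hydroxy aldehyde.

Step 11
Reactants: 14 (1R,2S,6S)-6-hydroxy-1,3-dimethyl-2-[(4-methyl-5-oxo-2,5-dihydrofuran-3-yl)methyl]cyclohex-3-ene-1-carbaldehyde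
Product: 15 (1S,5S,6R)-6-formyl-4,6-dimethyl-5-[(4-methyl-5-oxo-2,5-dihydrofuran-3-yl)methyl]cyclohex-3-en-1-yl acetate
Conditions: Ac2O, pyridine, DMAP (cat.), CH2Cl2, 0 °C
Reagents that add atoms: acetic anhydride CC(=O)OC(C)=O
Why: DMAP-catalysed acetylation installs the C14 acetate of the target, and the product cannot β-eliminate because the aldehyde has no α-hydrogen.

Step 12
Reactants: 16 (2S)-2-hydroxy-2-methylbutanedioic acid ((S)-citramalic acid)
Product: 17 (2S)-2-methylbutane-1,2,4-triol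
Conditions: BH3·SMe2, B(OMe)3, THF, 0 °C to rt; MeOH quench
Reagents that add atoms: none
Why: Borane reduces both carboxyl groups of the chiral-pool acid and leaves the tertiary carbinol centre (the future C5) untouched.

Step 13
Reactants: 17 (2S)-2-methylbutane-1,2,4-triol
Product: 18 2-[(4S)-2,2,4-trimethyl-1,3-dioxolan-4-yl]ethan-1-ol
Conditions: 2,2-dimethoxypropane, TsOH·H2O (cat.), CH2Cl2, rt
Reagents that add atoms: 2,2-dimethoxypropane COC(C)(C)OC
Why: Acetonide formation under equilibrating conditions favours the five-membered dioxolane across the 1,2-diol over the six-membered alternative, which frees the primary alcohol on the C3 side.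

Step 14
Reactants: 18 2-[(4S)-2,2,4-trimethyl-1,3-dioxolan-4-yl]ethan-1-ol
Product: 19 (4S)-4-(2-iodoethyl)-2,2,4-trimethyl-1,3-dioxolane
Conditions: I2, PPh3, imidazole, CH2Cl2, 0 °C to rt
Reagents that add atoms: iodine II
Why: Appel-type iodination converts the unhindered primary alcohol into the iodide under conditions that are buffered for the acetonide.

Step 15
Reactants: 19 (4S)-4-(2-iodoethyl)-2,2,4-trimethyl-1,3-dioxolane
Product: 21 {2-[(4S)-2,2,4-trimethyl-1,3-dioxolan-4-yl]ethyl}[(trimethylsilyl)methyl]zinc, via alkylzinc iodide 20 (not isolated)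
Conditions: Zn dust (activated with BrCH2CH2Br and Me3SiCl, cat.), THF, 40 °C; Me3SiCH2Li (1.0 equiv, pentane), −78 to 0 °C; THF removed in vacuo, toluene, filtration of LiI under argon
Reagents that add atoms: zinc [Zn]; (trimethylsilyl)methyllithium [Li]C[Si](C)(C)C
Why: Direct insertion of activated zinc into the primary C–I bond gives the alkylzinc iodide, whose oxygen sits γ to zinc and cannot β-eliminate, and transmetalation with Me3SiCH2Li gives the mixed diorganozinc in which the trimethylsilylmethyl group is a non-transferable ligand, so that one equivalent of the chiral-pool iodide furnishes one equivalent of transferable alkyl group.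

Step 16
Reactants: 15 (1S,5S,6R)-6-formyl-4,6-dimethyl-5-[(4-methyl-5-oxo-2,5-dihydrofuran-3-yl)methyl]cyclohex-3-en-1-yl acetate; 21 {2-[(4S)-2,2,4-trimethyl-1,3-dioxolan-4-yl]ethyl}[(trimethylsilyl)methyl]zinc
Product: 22 (1S,5S,6S)-6-{(1S)-1-hydroxy-3-[(4S)-2,2,4-trimethyl-1,3-dioxolan-4-yl]propyl}-4,6-dimethyl-5-[(4-methyl-5-oxo-2,5-dihydrofuran-3-yl)methyl]cyclohex-3-en-1-yl acetate
Conditions: 21 (2.5 equiv), Ti(OiPr)4 (2 equiv), (1R,2R)-N,N'-bis(trifluoromethanesulfonyl)cyclohexane-1,2-diamine (10 mol%), toluene, −20 °C; aq NH4Cl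
Reagents that add atoms: none
Why: The Ti(OiPr)4-promoted, bis-sulfonamide-catalysed addition of a mixed alkyl(trimethylsilylmethyl)zinc to an aldehyde transfers only the functionalised alkyl group, forms C2–C3 and should set C2 under catalyst control, while the mild reagent leaves the acetate and the butenolide alone.

Step 17
Reactants: 22 (1S,5S,6S)-6-{(1S)-1-hydroxy-3-[(4S)-2,2,4-trimethyl-1,3-dioxolan-4-yl]propyl}-4,6-dimethyl-5-[(4-methyl-5-oxo-2,5-dihydrofuran-3-yl)methyl]cyclohex-3-en-1-yl acetate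
Product: 23 (1S)-1-[(1S,2S,6S)-6-acetoxy-1,3-dimethyl-2-[(4-methyl-5-oxo-2,5-dihydrofuran-3-yl)methyl]cyclohex-3-en-1-yl]-3-[(4S)-2,2,4-trimethyl-1,3-dioxolan-4-yl]propyl 3-methylbutanoate
Conditions: (iPrCH2CO)2O, DMAP, Et3N, CH2Cl2, rt to 40 °C
Reagents that add atoms: 3-methylbutanoic anhydride CC(C)CC(=O)OC(=O)CC(C)C
Why: DMAP-catalysed acylation with the anhydride should esterify the hindered secondary C2 alcohol without touching the C2 configuration or the acetonide.

Step 18
Reactants: 23 (1S)-1-[(1S,2S,6S)-6-acetoxy-1,3-dimethyl-2-[(4-methyl-5-oxo-2,5-dihydrofuran-3-yl)methyl]cyclohex-3-en-1-yl]-3-[(4S)-2,2,4-trimethyl-1,3-dioxolan-4-yl]propyl 3-methylbutanoate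
Product: 24 (1S,4S)-1-[(1S,2S,6S)-6-acetoxy-1,3-dimethyl-2-[(4-methyl-5-oxo-2,5-dihydrofuran-3-yl)methyl]cyclohex-3-en-1-yl]-4,5-dihydroxy-4-methylpentyl 3-methylbutanoate
Conditions: AcOH/H2O (4:1), 40 °C
Reagents that add atoms: none
Why: Aqueous acid hydrolyses the dioxolane to the C5 tertiary and C6 primary alcohols under conditions that the two esters should survive.

Step 19
Reactants: 24 (1S,4S)-1-[(1S,2S,6S)-6-acetoxy-1,3-dimethyl-2-[(4-methyl-5-oxo-2,5-dihydrofuran-3-yl)methyl]cyclohex-3-en-1-yl]-4,5-dihydroxy-4-methylpentyl 3-methylbutanoate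
Product: 25 (1S,4S)-1-[(1S,2S,6S)-6-acetoxy-1,3-dimethyl-2-[(4-methyl-5-oxo-2,5-dihydrofuran-3-yl)methyl]cyclohex-3-en-1-yl]-4-hydroxy-4-methyl-5-oxopentyl 3-methylbutanoate
Conditions: (COCl)2, DMSO, CH2Cl2, −78 °C; Et3N, −78 to −20 °C
Reagents that add atoms: none
Why: Swern oxidation converts the primary alcohol into the non-enolisable α-hydroxy aldehyde and avoids the glycol cleavage that a hypervalent iodine oxidant could cause on the 1,2-diol.

Step 20
Reactants: 25 (1S,4S)-1-[(1S,2S,6S)-6-acetoxy-1,3-dimethyl-2-[(4-methyl-5-oxo-2,5-dihydrofuran-3-yl)methyl]cyclohex-3-en-1-yl]-4-hydroxy-4-methyl-5-oxopentyl 3-methylbutanoate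
Product: 28 (1S,2S,5S,10S,14S,6E)-14-acetoxy-2-(3-methylbutanoyloxy)-5-[(triethylsilyl)oxy]briara-6,8(17),11-trien-19,7-olide, via bis-silylated silyloxyfuran aldehyde 26 (not isolated), via silylated aldol macrocycle 27 (not isolated)
Conditions: Et3SiOTf (4 equiv), iPr2NEt (6 equiv), CH2Cl2 (1 mM, slow addition of 25), −78 to 0 °C; then DBU (5 equiv), rt
Reagents that add atoms: triethylsilyl trifluoromethanesulfonate CC[Si](CC)(CC)OS(=O)(=O)C(F)(F)F
Why: In this silylative vinylogous Mukaiyama aldol cyclization followed by E1cB loss of silanol, Et3SiOTf and the amine silylate the C5 hydroxyl and turn the butenolide into its aromatic 2-silyloxyfuran, whose C7 attacks the silyl-activated C6 aldehyde at high dilution, and DBU then removes the acidic C7 hydrogen and expels the C6 silyloxide, so that the C6=C7 bond should form with C5 and C8 cis as the ten-membered ring demands while the transient C6 and C7 stereocenters are erased.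

Step 21
Reactants: 28 (1S,2S,5S,10S,14S,6E)-14-acetoxy-2-(3-methylbutanoyloxy)-5-[(triethylsilyl)oxy]briara-6,8(17),11-trien-19,7-olide
Product: 29 (1S,2S,5S,10S,14S,6E)-14-acetoxy-5-hydroxy-2-(3-methylbutanoyloxy)briara-6,8(17),11-trien-19,7-olide (CNP0208239.1)
Conditions: HF·pyridine, pyridine, THF, 0 °C
Reagents that add atoms: none
Why: Buffered fluoride removes the tertiary triethylsilyl ether and should leave the two esters, the ylidene butenolide and the allylic tertiary alcohol unchanged.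

**Compound list**

1 | 3-[(tert-butyldimethylsilyl)oxy]propan-1-ol | OCCCO[Si](C)(C)C(C)(C)C | starting material
2 | 2-ethenyl-2-methyloxirane (isoprene monoxide, racemic) | CC1(CO1)C=C | starting material
3 | (2S,3S)-5-[(tert-butyldimethylsilyl)oxy]-2-ethenyl-2-methylpentane-1,3-diol | OC[C@](C)(C=C)[C@@H](O)CCO[Si](C)(C)C(C)(C)C | intermediate
4 | (4S,5S)-4-{2-[(tert-butyldimethylsilyl)oxy]ethyl}-5-ethenyl-2,2,5-trimethyl-1,3-dioxane | CC1(C)OC[C@](C)(C=C)[C@H](CCO[Si](C)(C)C(C)(C)C)O1 | intermediate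
5 | 4-hydroxy-3-methylfuran-2(5H)-one (3-methyltetronic acid) | CC1=C(O)COC1=O | starting material
6 | 4-bromo-3-methylfuran-2(5H)-one | CC1=C(Br)COC1=O | intermediate
7 | 4-[(E)-2-[(4S,5S)-4-{2-[(tert-butyldimethylsilyl)oxy]ethyl}-2,2,5-trimethyl-1,3-dioxan-5-yl]ethenyl]-3-methylfuran-2(5H)-one | CC1(C)OC[C@](C)(/C=C/C2=C(C)C(=O)OC2)[C@H](CCO[Si](C)(C)C(C)(C)C)O1 | intermediate
8 | 4-[(E)-2-[(4S,5S)-4-(2-hydroxyethyl)-2,2,5-trimethyl-1,3-dioxan-5-yl]ethenyl]-3-methylfuran-2(5H)-one | CC1(C)OC[C@](C)(/C=C/C2=C(C)C(=O)OC2)[C@H](CCO)O1 | intermediate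
9 | 2-[(4S,5S)-2,2,5-trimethyl-5-[(E)-2-(4-methyl-5-oxo-2,5-dihydrofuran-3-yl)ethenyl]-1,3-dioxan-4-yl]acetaldehyde | CC1(C)OC[C@](C)(/C=C/C2=C(C)C(=O)OC2)[C@H](CC=O)O1 | intermediate
10 | 4-[(E)-2-[(4S,5S)-4-[(2Z)-3-iodobut-2-en-1-yl]-2,2,5-trimethyl-1,3-dioxan-5-yl]ethenyl]-3-methylfuran-2(5H)-one | CC1(C)OC[C@](C)(/C=C/C2=C(C)C(=O)OC2)[C@H](C/C=C(\I)C)O1 | intermediate
11 | 3-methyl-4-{[(4aS,5S,8aS)-2,2,4a,6-tetramethyl-4a,5,8,8a-tetrahydro-4H-1,3-benzodioxin-5-yl]methylidene}oxolan-2-one (C8=C9 isomer of 12; alkene and C17 isomers) | CC1(C)O[C@H]2CC=C(C)[C@H](C=C3COC(=O)C3C)[C@@]2(C)CO1 | intermediate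
12 | 3-methyl-4-{[(4aS,5S,8aS)-2,2,4a,6-tetramethyl-4a,5,8,8a-tetrahydro-4H-1,3-benzodioxin-5-yl]methyl}furan-2(5H)-one | CC1(C)O[C@H]2CC=C(C)[C@H](CC3=C(C)C(=O)OC3)[C@@]2(C)CO1 | intermediate
13 | 4-{[(1S,5S,6S)-5-hydroxy-6-(hydroxymethyl)-2,6-dimethylcyclohex-2-en-1-yl]methyl}-3-methylfuran-2(5H)-one | O[C@H]1CC=C(C)[C@H](CC2=C(C)C(=O)OC2)[C@@]1(C)CO | intermediate
14 | (1R,2S,6S)-6-hydroxy-1,3-dimethyl-2-[(4-methyl-5-oxo-2,5-dihydrofuran-3-yl)methyl]cyclohex-3-ene-1-carbaldehyde | O[C@H]1CC=C(C)[C@H](CC2=C(C)C(=O)OC2)[C@@]1(C)C=O | intermediate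
15 | (1S,5S,6R)-6-formyl-4,6-dimethyl-5-[(4-methyl-5-oxo-2,5-dihydrofuran-3-yl)methyl]cyclohex-3-en-1-yl acetate | CC(=O)O[C@H]1CC=C(C)[C@H](CC2=C(C)C(=O)OC2)[C@@]1(C)C=O | intermediate
16 | (2S)-2-hydroxy-2-methylbutanedioic acid ((S)-citramalic acid) | C[C@](O)(CC(=O)O)C(=O)O | starting material
17 | (2S)-2-methylbutane-1,2,4-triol | C[C@](O)(CCO)CO | intermediate
18 | 2-[(4S)-2,2,4-trimethyl-1,3-dioxolan-4-yl]ethan-1-ol | C[C@]1(CCO)COC(C)(C)O1 | intermediate
19 | (4S)-4-(2-iodoethyl)-2,2,4-trimethyl-1,3-dioxolane | C[C@]1(CCI)COC(C)(C)O1 | intermediate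
20 | {2-[(4S)-2,2,4-trimethyl-1,3-dioxolan-4-yl]ethyl}zinc iodide | C[C@]1(CC[Zn]I)COC(C)(C)O1 | intermediate
21 | {2-[(4S)-2,2,4-trimethyl-1,3-dioxolan-4-yl]ethyl}[(trimethylsilyl)methyl]zinc | C[C@]1(CC[Zn]C[Si](C)(C)C)COC(C)(C)O1 | intermediate
22 | (1S,5S,6S)-6-{(1S)-1-hydroxy-3-[(4S)-2,2,4-trimethyl-1,3-dioxolan-4-yl]propyl}-4,6-dimethyl-5-[(4-methyl-5-oxo-2,5-dihydrofuran-3-yl)methyl]cyclohex-3-en-1-yl acetate | CC(=O)O[C@H]1CC=C(C)[C@H](CC2=C(C)C(=O)OC2)[C@@]1(C)[C@@H](O)CC[C@@]3(C)COC(C)(C)O3 | intermediate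
23 | (1S)-1-[(1S,2S,6S)-6-acetoxy-1,3-dimethyl-2-[(4-methyl-5-oxo-2,5-dihydrofuran-3-yl)methyl]cyclohex-3-en-1-yl]-3-[(4S)-2,2,4-trimethyl-1,3-dioxolan-4-yl]propyl 3-methylbutanoate | CC(=O)O[C@H]1CC=C(C)[C@H](CC2=C(C)C(=O)OC2)[C@@]1(C)[C@@H](OC(=O)CC(C)C)CC[C@@]3(C)COC(C)(C)O3 | intermediate
24 | (1S,4S)-1-[(1S,2S,6S)-6-acetoxy-1,3-dimethyl-2-[(4-methyl-5-oxo-2,5-dihydrofuran-3-yl)methyl]cyclohex-3-en-1-yl]-4,5-dihydroxy-4-methylpentyl 3-methylbutanoate | CC(=O)O[C@H]1CC=C(C)[C@H](CC2=C(C)C(=O)OC2)[C@@]1(C)[C@@H](OC(=O)CC(C)C)CC[C@](C)(O)CO | intermediate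
25 | (1S,4S)-1-[(1S,2S,6S)-6-acetoxy-1,3-dimethyl-2-[(4-methyl-5-oxo-2,5-dihydrofuran-3-yl)methyl]cyclohex-3-en-1-yl]-4-hydroxy-4-methyl-5-oxopentyl 3-methylbutanoate | CC(=O)O[C@H]1CC=C(C)[C@H](CC2=C(C)C(=O)OC2)[C@@]1(C)[C@@H](OC(=O)CC(C)C)CC[C@](C)(O)C=O | intermediate
26 | (1S,4S)-1-[(1S,2S,6S)-6-acetoxy-1,3-dimethyl-2-({4-methyl-5-[(triethylsilyl)oxy]furan-3-yl}methyl)cyclohex-3-en-1-yl]-4-methyl-5-oxo-4-[(triethylsilyl)oxy]pentyl 3-methylbutanoate | CC(=O)O[C@H]1CC=C(C)[C@H](Cc2coc(O[Si](CC)(CC)CC)c2C)[C@@]1(C)[C@@H](OC(=O)CC(C)C)CC[C@](C)(O[Si](CC)(CC)CC)C=O | intermediate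
27 | (1S,2S,5S,10S,14S)-14-acetoxy-2-(3-methylbutanoyloxy)-5,6-bis[(triethylsilyl)oxy]briara-8(17),11-dien-19,7-olide (C6 and C7 epimers) | CC(=O)O[C@H]1CC=C(C)[C@@H]2CC3=C(C)C(=O)OC3C(O[Si](CC)(CC)CC)[C@@](C)(O[Si](CC)(CC)CC)CC[C@H](OC(=O)CC(C)C)[C@@]12C | intermediate
28 | (1S,2S,5S,10S,14S,6E)-14-acetoxy-2-(3-methylbutanoyloxy)-5-[(triethylsilyl)oxy]briara-6,8(17),11-trien-19,7-olide | CC(=O)O[C@H]1CC=C(C)[C@@H]2CC3=C(C)C(=O)O/C3=C/[C@@](C)(O[Si](CC)(CC)CC)CC[C@H](OC(=O)CC(C)C)[C@@]12C | intermediate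
29 | (1S,2S,5S,10S,14S,6E)-14-acetoxy-5-hydroxy-2-(3-methylbutanoyloxy)briara-6,8(17),11-trien-19,7-olide (CNP0208239.1) | CC(=O)O[C@H]1CC=C(C)[C@@H]2CC3=C(C)C(=O)O/C3=C/[C@@](C)(O)CC[C@H](OC(=O)CC(C)C)[C@@]12C | target

**Step count**

Total step count: 21.
Longest linear sequence: 16 steps (steps 1, 2, 4–11 and 16–21, from compound 1).

**Steps most likely to fail, with fallbacks**

Step 20. The ring closure may lose to intermolecular aldol oligomerisation or to protodesilylation of the silyloxyfuran because of the transannular strain of the forming ten-membered ring, and the elimination may give the wrong C6=C7 geometry. The fallback closes the ring by an intramolecular Wittig reaction instead of an aldol. It sets out from aldehyde 25: Et3SiOTf and Et3N at −78 °C give the bis-silylated silyloxyfuran 26, which is brominated at C7 with N-bromosuccinimide at −78 °C to the 5-bromobutenolide aldehyde (1S,4S)-1-[(1S,2S,6S)-6-acetoxy-2-[(2-bromo-4-methyl-5-oxo-2,5-dihydrofuran-3-yl)methyl]-1,3-dimethylcyclohex-3-en-1-yl]-4-methyl-5-oxo-4-[(triethylsilyl)oxy]pentyl 3-methylbutanoate F1. PPh3 in MeCN displaces the allylic bromide to give the corresponding (butenolid-5-yl)triphenylphosphonium bromide F2. Slow addition of F2 to Et3N in CH2Cl2 at high dilution generates the stabilised ylide, whose Wittig reaction with the C6 aldehyde forms the C6=C7 bond directly, and the route is rejoined at 28.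

Step 8. The vinyl radical may be reduced before it cyclises, may undergo a 1,6-hydrogen shift, or may add with eroded facial selectivity at C10. The fallback replaces the radical chain by a polar organonickel cyclization and makes no new compound (F0). It sets out from 10 and uses Ni(cod)2 (1.5 equiv) and Et3N in MeCN at rt: oxidative addition of zerovalent nickel into the C–I bond (here the Z geometry from step 7 is required), syn-carbometalation of C10=C9 through the same acetonide-locked chair, and protonation of the nickel dienolate on work-up. A brief DBU treatment then rejoins the route at 12.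

Step 16. Alkyl transfer to the neopentyl aldehyde may be slow, and the facial selectivity may be poor if the substrate bias opposes the catalyst or if residual lithium salt promotes an uncatalysed addition. The fallback sets the C2 stereocenter by ketone reduction instead of by C–C bond formation. It sets out from 22 obtained as a mixture of C2 epimers: Dess–Martin periodinane oxidation gives the ketone (1S,5S,6R)-4,6-dimethyl-5-[(4-methyl-5-oxo-2,5-dihydrofuran-3-yl)methyl]-6-{3-[(4S)-2,2,4-trimethyl-1,3-dioxolan-4-yl]propanoyl}cyclohex-3-en-1-yl acetate F3. CBS reduction with (R)-2-methyl-CBS-oxazaborolidine and catecholborane in toluene at −78 to −40 °C (quaternary C1 as the large group, the CH2CH2 chain as the small one; the (S)-oxazaborolidine is used if the sense is the reverse) should return the (S) carbinol, and the route is rejoined at 22.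

**Further compounds**

F1 | step 20 | (1S,4S)-1-[(1S,2S,6S)-6-acetoxy-2-[(2-bromo-4-methyl-5-oxo-2,5-dihydrofuran-3-yl)methyl]-1,3-dimethylcyclohex-3-en-1-yl]-4-methyl-5-oxo-4-[(triethylsilyl)oxy]pentyl 3-methylbutanoate (C7 epimers) | CC(=O)O[C@H]1CC=C(C)[C@H](CC2=C(C)C(=O)OC2Br)[C@@]1(C)[C@@H](OC(=O)CC(C)C)CC[C@](C)(O[Si](CC)(CC)CC)C=O
F2 | step 20 | (butenolid-5-yl)triphenylphosphonium bromide derived from F1 (C7 epimers) | CC(=O)O[C@H]1CC=C(C)[C@H](CC2=C(C)C(=O)OC2[P+](c3ccccc3)(c3ccccc3)c3ccccc3)[C@@]1(C)[C@@H](OC(=O)CC(C)C)CC[C@](C)(O[Si](CC)(CC)CC)C=O.[Br-]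
F0 | step 8 | none | none
F3 | step 16 | (1S,5S,6R)-4,6-dimethyl-5-[(4-methyl-5-oxo-2,5-dihydrofuran-3-yl)methyl]-6-{3-[(4S)-2,2,4-trimethyl-1,3-dioxolan-4-yl]propanoyl}cyclohex-3-en-1-yl acetate | CC(=O)O[C@H]1CC=C(C)[C@H](CC2=C(C)C(=O)OC2)[C@@]1(C)C(=O)CC[C@@]3(C)COC(C)(C)O3
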